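**Retrosynthetic overview**
Target ⇒ acetylation/desilylation ⇒ Heck coupling with myrcene ⇒ oxidative transposition to the C7 enal ⇒ trans opening of a C1–C2 epoxide by an alkenyl Grignard/copper reagent ⇒ spiro[4.5]dec-7-en-1-one.
The strategy rests on the adjacent C5 (quaternary, spiro) and C6 (tertiary) atoms of ring A (C5–C10), with the ring B carbonyl C1 on C5 and a C7–C8 double bond in reach: the γ,δ-unsaturated ketone retron of a Claisen rearrangement of the allyl vinyl ether C5=C1–O–C8–C7=C6.
Ring order: ring B is bought as a cyclopentene; a fused dihydropyran is closed on it by copper-catalysed O-vinylation; ring A is formed last, by Claisen ring contraction of that pyran.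
C8 comes from a catalytic asymmetric aldol and C10 from chelation-controlled methyl addition in the open chain; methyl addition to the closed dihydropyranone is avoided because axial attack trans to the C8 arm would give the C10 epimer.
C7 is carried as a Z methyl enol ether (a silyl enol ether would hand its silicon to the neighbouring C8 alkoxide) and the chain oxygen as a tert-butyldiphenylsilyl ether.

Key step: step 11

Remarks. Atom numbers are those of the spiro[4.5]decane core of the target and are used for all intermediates. TBDPS = tert-butyldiphenylsilyl, TBS = tert-butyldimethylsilyl, TES = triethylsilyl, TMS = trimethylsilyl.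
Assumption: the (S,S)-ProPhenol/zinc catalyst of step 7 is taken to give the 3R aldol; if the sense of induction is the opposite, the (R,R)-ligand is used.

**Route**

Step 1
Reactants: 1 butane-1,4-diol
Product: 2 4-(TBDPS-oxy)butan-1-ol
Conditions: NaH (1 equiv), THF, 0 °C; t-BuPh2SiCl
Reagents that add atoms: tert-butyl(chloro)diphenylsilane, CC(C)(C)[Si](Cl)(c1ccccc1)c1ccccc1
Why: O-silylation of the sparingly soluble monosodium alkoxide of the symmetric diol should stop after one silyl group.

Step 2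
Reactants: 2 4-(TBDPS-oxy)butan-1-ol
Product: 3 4-(TBDPS-oxy)butanal
Conditions: PhI(OAc)2, TEMPO (cat.), CH2Cl2, rt
Reagents that add atoms: none
Why: TEMPO-catalysed oxidation with PhI(OAc)2 takes the primary alcohol to the aldehyde without over-oxidation and leaves the silyl ether intact.

Step 3
Reactants: 3 4-(TBDPS-oxy)butanal; 4 methyl 2-(dimethoxyphosphoryl)-2-methoxyacetate
Product: 5 methyl (2Z)-6-(TBDPS-oxy)-2-methoxyhex-2-enoate
Conditions: NaH, THF, 0 °C to rt
Reagents that add atoms: none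
Why: Horner–Wadsworth–Emmons olefination places the ester trans to the chain, so the methoxy group is cis to it (Z), the geometry later needed at C6=C7.

Step 4
Reactants: 5 methyl (2Z)-6-(TBDPS-oxy)-2-methoxyhex-2-enoate
Product: 6 (2Z)-6-(TBDPS-oxy)-2-methoxyhex-2-en-1-ol
Conditions: iBu2AlH (2.2 equiv), CH2Cl2, −78 °C; Rochelle salt
Reagents that add atoms: none
Why: Hydride reduction of the ester with iBu2AlH gives the allylic alcohol at low temperature without touching the enol ether or the silyl ether.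

Step 5
Reactants: 6 (2Z)-6-(TBDPS-oxy)-2-methoxyhex-2-en-1-ol
Product: 7 (2Z)-6-(TBDPS-oxy)-2-methoxyhex-2-enal
Conditions: MnO2, CH2Cl2, rt
Reagents that add atoms: none
Why: MnO2 oxidation of the allylic alcohol is neutral and spares the acid-labile enol ether.

Step 6
Reactants: 8 1,2-dibromocyclopentene
Product: 10 1-(2-bromocyclopent-1-en-1-yl)ethan-1-one, via (2-bromocyclopent-1-en-1-yl)lithium 9 (not isolated)
Conditions: n-BuLi (1 equiv), THF, −78 °C; MeC(O)N(OMe)Me; aq. NH4Cl
Reagents that add atoms: N-methoxy-N-methylacetamide, CC(=O)N(C)OC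
Why: Bromine–lithium exchange of one vinylic bromide and acylation with the Weinreb amide should give the methyl ketone without over-addition.

Step 7
Reactants: 10 1-(2-bromocyclopent-1-en-1-yl)ethan-1-one; 7 (2Z)-6-(TBDPS-oxy)-2-methoxyhex-2-enal
Product: 11 (3R,4Z)-1-(2-bromocyclopent-1-en-1-yl)-8-(TBDPS-oxy)-3-hydroxy-4-methoxyoct-4-en-1-one
Conditions: Et2Zn (cat.), (S,S)-ProPhenol (cat.), 4 Å MS, THF, 0 °C
Reagents that add atoms: none
Why: The dinuclear zinc–ProPhenol direct aldol (Trost) of a methyl vinyl ketone-type donor adds the zinc enolate to one face of the aldehyde, so C8 (R) is set by the catalyst, and the neutral medium spares the enol ether.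

Step 8
Reactants: 11 (3R,4Z)-1-(2-bromocyclopent-1-en-1-yl)-8-(TBDPS-oxy)-3-hydroxy-4-methoxyoct-4-en-1-one
Product: 12 (2S,4R,5Z)-2-(2-bromocyclopent-1-en-1-yl)-9-(TBDPS-oxy)-5-methoxynon-5-ene-2,4-diol
Conditions: MeMgBr (3 equiv), CH2Cl2–Et2O, −78 °C; aq. NH4Cl
Reagents that add atoms: methylmagnesium bromide, C[Mg]Br
Why: Chelation-controlled Grignard addition: the magnesium alkoxide of C8–OH binds the ketone in a six-membered chelate with the C8 arm equatorial and methyl enters axially, which should give the syn-1,3-diol and set C10 (S).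

Step 9
Reactants: 12 (2S,4R,5Z)-2-(2-bromocyclopent-1-en-1-yl)-9-(TBDPS-oxy)-5-methoxynon-5-ene-2,4-diol
Product: 13 (2R,4S)-2-[(1Z)-5-(TBDPS-oxy)-1-methoxypent-1-en-1-yl]-4-methyl-2,3,4,5,6,7-hexahydrocyclopenta[b]pyran-4-ol
Conditions: CuI (cat.), 3,4,7,8-tetramethyl-1,10-phenanthroline (cat.), Cs2CO3, PhMe, 90 °C
Reagents that add atoms: none
Why: Copper-catalysed intramolecular O-vinylation (Ullmann-type C–O coupling) joins the secondary alkoxide to the cis vinyl bromide in a six-membered ring, the tertiary alkoxide cannot close, and neither carbinol centre is touched.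

Step 10
Reactants: 13 (2R,4S)-2-[(1Z)-5-(TBDPS-oxy)-1-methoxypent-1-en-1-yl]-4-methyl-2,3,4,5,6,7-hexahydrocyclopenta[b]pyran-4-ol
Product: 14 (2R,4S)-2-[(1Z)-5-(TBDPS-oxy)-1-methoxypent-1-en-1-yl]-4-methyl-4-(TMS-oxy)-2,3,4,5,6,7-hexahydrocyclopenta[b]pyran
Conditions: 1-(trimethylsilyl)imidazole, CH2Cl2, rt; chromatography on Et3N-treated silica
Reagents that add atoms: 1-(trimethylsilyl)imidazole, C[Si](C)(C)n1ccnc1
Why: O-silylation with a neutral silyl donor caps the tertiary allylic alcohol without acid, which would ionise the C10–O bond.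

Step 11
Reactants: 14 (2R,4S)-2-[(1Z)-5-(TBDPS-oxy)-1-methoxypent-1-en-1-yl]-4-methyl-4-(TMS-oxy)-2,3,4,5,6,7-hexahydrocyclopenta[b]pyran
Product: 15 (5R,6S,10S)-6-[3-(TBDPS-oxy)propyl]-7-methoxy-10-methyl-10-(TMS-oxy)spiro[4.5]dec-7-en-1-one
Conditions: PhMe (dilute), N,O-bis(trimethylsilyl)acetamide (0.1 equiv), base-washed sealed tube, 200 °C
Reagents that add atoms: none
Why: Heating breaks the O–C8 bond while C5 bonds to C6 in a concerted suprafacial [3,3] shift of the allyl vinyl ether C5=C1–O–C8–C7=C6; because C9–C10 ties C8 to C5, the six atoms can only adopt a bicyclo[2.2.2]-like boat. The closest known reaction is the thermal Claisen ring contraction of 2-alkenyl-3,4-dihydro-2H-pyrans to 4-acylcyclohexenes, and allyl vinyl ethers with an alkoxy group on the central allyl carbon are known to rearrange, only more slowly. Ring A closes through the new C5–C6 bond as the third bridge of this boat, a six-membered carbocycle formed by contraction of the pyran, whose oxygen ends as the C1 carbonyl. C5 is fixed by C8, since the alkenyl arm reaches C5 only on the ring face on which it stands, trans to the C10 siloxy group, so that C10–O ends cis to C1; C6 is fixed by the Z enol ether, whose chain points away from the ring (trans to C8) and therefore also ends cis to C1. The step needs the [3,3] path to win over ionisation of the allylic C10–O bond and over a 1,3-shift; the tether makes 1,3-closure a cyclobutane, and base-washed glass, a silylating scavenger and a non-polar medium should suppress ionisation.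

Step 12
Reactants: 15 (5R,6S,10S)-6-[3-(TBDPS-oxy)propyl]-7-methoxy-10-methyl-10-(TMS-oxy)spiro[4.5]dec-7-en-1-one
Product: 16 C1 enol triflate of 15 (spiro[4.5]deca-1,7-dien-1-yl trifluoromethanesulfonate)
Conditions: KN(SiMe3)2, THF, −78 °C; PhNTf2
Reagents that add atoms: N-phenylbis(trifluoromethanesulfonimide), O=S(=O)(N(c1ccccc1)S(=O)(=O)C(F)(F)F)C(F)(F)F
Why: Enol triflate formation by deprotonation at C2, the only enolisable position, gives a handle for removing the carbonyl oxygen, and the C10 silyl ether prevents retro-aldol cleavage.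

Step 13
Reactants: 16 C1 enol triflate of 15
Product: 17 6-[3-(TBDPS-oxy)propyl]-7-methoxy-10-methyl-10-(TMS-oxy)spiro[4.5]deca-1,7-diene
Conditions: Pd(OAc)2 (cat.), PPh3, Bu3N, HCO2H, DMF, 60 °C
Reagents that add atoms: none
Why: Palladium-catalysed formate reduction of the enol triflate gives the C1=C2 alkene without touching the enol ether.

Step 14
Reactants: 17 6-[3-(TBDPS-oxy)propyl]-7-methoxy-10-methyl-10-(TMS-oxy)spiro[4.5]deca-1,7-diene
Product: 18 6-[3-(TBDPS-oxy)propyl]-10-hydroxy-10-methylspiro[4.5]dec-1-en-7-one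
Conditions: 1 M HCl, THF, 0 °C
Reagents that add atoms: water, O
Why: Acid hydrolysis of the methyl enol ether proceeds by protonation at C8, which leaves C6 untouched, and the same acid cleaves the tertiary TMS ether while the TBDPS ether survives.

Step 15
Reactants: 18 6-[3-(TBDPS-oxy)propyl]-10-hydroxy-10-methylspiro[4.5]dec-1-en-7-one
Product: 19 1,2-epoxide of 18 with the epoxide oxygen cis to C10
Conditions: VO(acac)2 (cat.), t-BuOOH, CH2Cl2, 0 °C to rt
Reagents that add atoms: tert-butyl hydroperoxide, CC(C)(C)OO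
Why: Hydroxyl-directed epoxidation of the homoallylic C10 alcohol delivers oxygen to the alkene face on the side of C10, which sets C1 with its oxygen cis to C10.

Step 16
Reactants: 19 1,2-epoxide of 18
Product: 20 1,2-epoxy-7-(prop-1-en-2-yl)spiro[4.5]decane-7,10-diol (C7 configuration of no consequence)
Conditions: CH2=C(CH3)MgBr, CeCl3, THF, −78 °C; aq. NH4Cl
Reagents that add atoms: isopropenylmagnesium bromide, CC(=C)[Mg]Br
Why: Organocerium 1,2-addition to the hindered C7 ketone occurs without enolisation, so C6 is not epimerised, and the epoxide is spared at this temperature.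

Step 17
Reactants: 21 tert-butyldimethyl(prop-2-yn-1-yloxy)silane
Product: 22 (Z)-tert-butyldimethyl{[2-(tributylstannyl)-3-(trimethylsilyl)prop-2-en-1-yl]oxy}silane
Conditions: Me3Si–SnBu3, Pd(PPh3)4 (cat.), THF, 65 °C
Reagents that add atoms: tributyl(trimethylsilyl)stannane, C[Si](C)(C)[Sn](CCCC)(CCCC)CCCC
Why: Palladium-catalysed silylstannation of the terminal alkyne adds Si and Sn cis, with tin at the internal and silicon at the terminal carbon.

Step 18
Reactants: 22 (Z)-tert-butyldimethyl{[2-(tributylstannyl)-3-(trimethylsilyl)prop-2-en-1-yl]oxy}silane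
Product: 23 (Z)-tert-butyl{[2-iodo-3-(trimethylsilyl)prop-2-en-1-yl]oxy}dimethylsilane
Conditions: I2 (1 equiv), CH2Cl2, 0 °C
Reagents that add atoms: iodine, II
Why: Iododestannylation replaces tin with retention of the alkene geometry and leaves the less reactive vinylsilane in place.

Step 19
Reactants: 20 1,2-epoxy-7-(prop-1-en-2-yl)spiro[4.5]decane-7,10-diol; 23 (Z)-tert-butyl{[2-iodo-3-(trimethylsilyl)prop-2-en-1-yl]oxy}dimethylsilane
Product: 26 C2-alkenyl spiro[4.5]decane-1,7,10-triol, via alkenyllithium 24 (not isolated), via alkenylmagnesium bromide 25 (not isolated)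
Conditions: 23 (4 equiv), t-BuLi (2 equiv per iodide), Et2O, −78 °C; MgBr2·OEt2; then 20, CuI (cat.), THF, −30 to 0 °C; aq. NH4Cl
Reagents that add atoms: none
Why: Copper-catalysed Grignard opening of the epoxide occurs with inversion at the less hindered C2, remote from the spiro centre, which gives the trans-2-alkenyl alcohol and so sets C2 while C1 keeps its oxygen; the alkenyl metal keeps its geometry.

Step 20
Reactants: 26 C2-alkenyl spiro[4.5]decane-1,7,10-triol
Product: 27 1-O-TES ether of 26
Conditions: Et3SiCl, imidazole, DMAP (cat.), DMF, 0 °C to rt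
Reagents that add atoms: chlorotriethylsilane, CC[Si](Cl)(CC)CC
Why: Silylation with Et3SiCl and imidazole takes the secondary C1 alcohol and not the two tertiary alcohols, so C1 is shielded from the oxidant of the next step.

Step 21
Reactants: 27 1-O-TES ether of 26
Product: 28 (2Z)-2-(spiro[4.5]decan-7-ylidene)propanal with the formyl group on the C6 side
Conditions: [C5H5NH][CrO3Cl], 4 Å MS, CH2Cl2, rt
Reagents that add atoms: pyridinium chlorochromate, [nH+]1ccccc1.[O-][Cr](=O)(=O)Cl
Why: Dauben–Babler oxidative 1,3-transposition: the chromate ester of the tertiary allylic alcohol shifts [3,3] and is oxidised to the enal, and the methyl group should turn toward the less substituted C8 so that the formyl group lies on the C6 side.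

Step 22
Reactants: 28 (2Z)-2-(spiro[4.5]decan-7-ylidene)propanal
Product: 29 (E)-alkenyl iodide from 28 (I in place of SiMe3)
Conditions: N-iodosuccinimide, MeCN–ClCH2CN, 0 °C to rt
Reagents that add atoms: N-iodosuccinimide, O=C1CCC(=O)N1I
Why: Iododesilylation by ipso attack on the vinylsilane proceeds with retention and leaves the electron-poor enal alkene alone.

Step 23
Reactants: 29 (E)-alkenyl iodide from 28; 30 myrcene (7-methyl-3-methylideneocta-1,6-diene)
Product: 31 fully protected triene
Conditions: Pd(OAc)2 (cat.), K2CO3, Bu4NCl, DMF, 50 °C; myrcene in excess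
Reagents that add atoms: none
Why: Heck reaction under Jeffery conditions: the alkenylpalladium species adds to the unsubstituted end of the monosubstituted vinyl group of myrcene and syn β-hydride elimination gives the E-diene, with the geometry of the iodide kept.

Step 24
Reactants: 31 fully protected triene
Product: 32 diol with C1–OH and the side-chain CH2OH free
Conditions: HF·pyridine, pyridine, THF, 0 °C
Reagents that add atoms: none
Why: Buffered fluoride desilylation cleaves the primary allylic TBS ether and the secondary TES ether and leaves the more robust TBDPS ether.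

Step 25
Reactants: 32 diol with C1–OH and the side-chain CH2OH free
Product: 33 side-chain mono-acetate
Conditions: Ac2O (1.1 equiv), 2,4,6-collidine, CH2Cl2, −20 to 0 °C
Reagents that add atoms: acetic anhydride, CC(=O)OC(C)=O
Why: Selective acylation takes the unhindered primary allylic alcohol in preference to the neopentyl-type secondary C1 alcohol and the tertiary C10 alcohol.

Step 26
Reactants: 33 side-chain mono-acetate
Product: 34 CNP0204268.2
Conditions: Bu4NF, AcOH, THF, rt
Reagents that add atoms: none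
Why: Fluoride desilylation buffered with acetic acid removes the last silyl ether without cleaving the acetate or isomerising the enal and the triene.

**Compound list**
1 | butane-1,4-diol | OCCCCO | starting material
2 | 4-[(tert-butyldiphenylsilyl)oxy]butan-1-ol | OCCCCO[Si](c1ccccc1)(c1ccccc1)C(C)(C)C | intermediate
3 | 4-[(tert-butyldiphenylsilyl)oxy]butanal | O=CCCCO[Si](c1ccccc1)(c1ccccc1)C(C)(C)C | intermediate
4 | methyl 2-(dimethoxyphosphoryl)-2-methoxyacetate | COC(C(=O)OC)P(=O)(OC)OC | starting material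
5 | methyl (2Z)-6-[(tert-butyldiphenylsilyl)oxy]-2-methoxyhex-2-enoate | COC(=O)/C(OC)=C/CCCO[Si](c1ccccc1)(c1ccccc1)C(C)(C)C | intermediate
6 | (2Z)-6-[(tert-butyldiphenylsilyl)oxy]-2-methoxyhex-2-en-1-ol | OC/C(OC)=C/CCCO[Si](c1ccccc1)(c1ccccc1)C(C)(C)C | intermediate
7 | (2Z)-6-[(tert-butyldiphenylsilyl)oxy]-2-methoxyhex-2-enal | O=C/C(OC)=C/CCCO[Si](c1ccccc1)(c1ccccc1)C(C)(C)C | intermediate
8 | 1,2-dibromocyclopentene | BrC1=C(Br)CCC1 | starting material
9 | (2-bromocyclopent-1-en-1-yl)lithium | [Li]C1=C(Br)CCC1 | intermediate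
10 | 1-(2-bromocyclopent-1-en-1-yl)ethan-1-one | CC(=O)C1=C(Br)CCC1 | intermediate
11 | (3R,4Z)-1-(2-bromocyclopent-1-en-1-yl)-8-[(tert-butyldiphenylsilyl)oxy]-3-hydroxy-4-methoxyoct-4-en-1-one | O=C(C[C@@H](O)/C(OC)=C/CCCO[Si](c1ccccc1)(c1ccccc1)C(C)(C)C)C1=C(Br)CCC1 | intermediate
12 | (2S,4R,5Z)-2-(2-bromocyclopent-1-en-1-yl)-9-[(tert-butyldiphenylsilyl)oxy]-5-methoxynon-5-ene-2,4-diol | C[C@](O)(C[C@@H](O)/C(OC)=C/CCCO[Si](c1ccccc1)(c1ccccc1)C(C)(C)C)C1=C(Br)CCC1 | intermediate
13 | (2R,4S)-2-{(1Z)-5-[(tert-butyldiphenylsilyl)oxy]-1-methoxypent-1-en-1-yl}-4-methyl-2,3,4,5,6,7-hexahydrocyclopenta[b]pyran-4-ol | C1CCC2=C1O[C@@H](/C(OC)=C/CCCO[Si](c3ccccc3)(c3ccccc3)C(C)(C)C)C[C@]2(C)O | intermediate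
14 | (2R,4S)-2-{(1Z)-5-[(tert-butyldiphenylsilyl)oxy]-1-methoxypent-1-en-1-yl}-4-methyl-4-[(trimethylsilyl)oxy]-2,3,4,5,6,7-hexahydrocyclopenta[b]pyran (Claisen precursor) | C1CCC2=C1O[C@@H](/C(OC)=C/CCCO[Si](c3ccccc3)(c3ccccc3)C(C)(C)C)C[C@]2(C)O[Si](C)(C)C | intermediate
15 | (5R,6S,10S)-6-{3-[(tert-butyldiphenylsilyl)oxy]propyl}-7-methoxy-10-methyl-10-[(trimethylsilyl)oxy]spiro[4.5]dec-7-en-1-one (Claisen product; chain and C10–O both cis to C1) | C1CC[C@]2([C@H](CCCO[Si](c3ccccc3)(c3ccccc3)C(C)(C)C)C(OC)=CC[C@]2(C)O[Si](C)(C)C)C1=O | intermediate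
16 | 6-{3-[(tert-butyldiphenylsilyl)oxy]propyl}-7-methoxy-10-methyl-10-[(trimethylsilyl)oxy]spiro[4.5]deca-1,7-dien-1-yl trifluoromethanesulfonate, ring configuration as in 15 | C1CC[C@]2([C@H](CCCO[Si](c3ccccc3)(c3ccccc3)C(C)(C)C)C(OC)=CC[C@]2(C)O[Si](C)(C)C)C(OS(=O)(=O)C(F)(F)F)=1 | intermediate
17 | 6-{3-[(tert-butyldiphenylsilyl)oxy]propyl}-7-methoxy-10-methyl-10-[(trimethylsilyl)oxy]spiro[4.5]deca-1,7-diene, configuration as in 15 | C1CC[C@]2([C@H](CCCO[Si](c3ccccc3)(c3ccccc3)C(C)(C)C)C(OC)=CC[C@]2(C)O[Si](C)(C)C)C=1 | intermediate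
18 | 6-{3-[(tert-butyldiphenylsilyl)oxy]propyl}-10-hydroxy-10-methylspiro[4.5]dec-1-en-7-one, configuration as in 15 | C1CC[C@]2([C@H](CCCO[Si](c3ccccc3)(c3ccccc3)C(C)(C)C)C(=O)CC[C@]2(C)O)C=1 | intermediate
19 | 1,2-epoxy-6-{3-[(tert-butyldiphenylsilyl)oxy]propyl}-10-hydroxy-10-methylspiro[4.5]decan-7-one, epoxide oxygen cis to C10 | [C@H]1(O2)CC[C@]3([C@H](CCCO[Si](c4ccccc4)(c4ccccc4)C(C)(C)C)C(=O)CC[C@]3(C)O)[C@H]12 | intermediate
20 | 1,2-epoxy-6-{3-[(tert-butyldiphenylsilyl)oxy]propyl}-10-methyl-7-(prop-1-en-2-yl)spiro[4.5]decane-7,10-diol, C7 unassigned | [C@H]1(O2)CC[C@]3([C@H](CCCO[Si](c4ccccc4)(c4ccccc4)C(C)(C)C)C(O)(C(C)=C)CC[C@]3(C)O)[C@H]12 | intermediate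
21 | tert-butyldimethyl(prop-2-yn-1-yloxy)silane | C#CCO[Si](C)(C)C(C)(C)C | starting material
22 | (Z)-tert-butyldimethyl{[2-(tributylstannyl)-3-(trimethylsilyl)prop-2-en-1-yl]oxy}silane | CC(C)(C)[Si](C)(C)OC/C(=C/[Si](C)(C)C)[Sn](CCCC)(CCCC)CCCC | intermediate
23 | (Z)-tert-butyl{[2-iodo-3-(trimethylsilyl)prop-2-en-1-yl]oxy}dimethylsilane | CC(C)(C)[Si](C)(C)OC/C(I)=C/[Si](C)(C)C | intermediate
24 | [(E)-1-{[(tert-butyldimethylsilyl)oxy]methyl}-2-(trimethylsilyl)ethenyl]lithium | CC(C)(C)[Si](C)(C)OC/C([Li])=C/[Si](C)(C)C | intermediate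
25 | [(Z)-1-{[(tert-butyldimethylsilyl)oxy]methyl}-2-(trimethylsilyl)ethenyl]magnesium bromide | CC(C)(C)[Si](C)(C)OC/C([Mg]Br)=C/[Si](C)(C)C | intermediate
26 | 2-[(E)-1-{[(tert-butyldimethylsilyl)oxy]methyl}-2-(trimethylsilyl)ethenyl]-6-{3-[(tert-butyldiphenylsilyl)oxy]propyl}-10-methyl-7-(prop-1-en-2-yl)spiro[4.5]decane-1,7,10-triol; C1–OH cis to C10, C2 arm trans to C1–OH, C7 unassigned | C[Si](C)(C)/C=C(/CO[Si](C)(C)C(C)(C)C)[C@@H]1CC[C@]2([C@H](CCCO[Si](c3ccccc3)(c3ccccc3)C(C)(C)C)C(O)(C(C)=C)CC[C@]2(C)O)[C@H]1O | intermediate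
27 | 1-O-triethylsilyl ether of 26 | C[Si](C)(C)/C=C(/CO[Si](C)(C)C(C)(C)C)[C@@H]1CC[C@]2([C@H](CCCO[Si](c3ccccc3)(c3ccccc3)C(C)(C)C)C(O)(C(C)=C)CC[C@]2(C)O)[C@H]1O[Si](CC)(CC)CC | intermediate
28 | (2Z)-2-[spiro[4.5]decan-7-ylidene]propanal carrying the substituents of 27 (C1 OTES, C2 alkenylsilane arm, C6 silyloxypropyl, C10 OH); CHO on the C6 side | C[Si](C)(C)/C=C(/CO[Si](C)(C)C(C)(C)C)[C@@H]1CC[C@]2([C@H](CCCO[Si](c3ccccc3)(c3ccccc3)C(C)(C)C)/C(=C(/C)C=O)CC[C@]2(C)O)[C@H]1O[Si](CC)(CC)CC | intermediate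
29 | alkenyl iodide: as 28 with the C2 arm (E)-1-{[(tert-butyldimethylsilyl)oxy]methyl}-2-iodoethenyl | I/C=C(/CO[Si](C)(C)C(C)(C)C)[C@@H]1CC[C@]2([C@H](CCCO[Si](c3ccccc3)(c3ccccc3)C(C)(C)C)/C(=C(/C)C=O)CC[C@]2(C)O)[C@H]1O[Si](CC)(CC)CC | intermediate
30 | myrcene (7-methyl-3-methylideneocta-1,6-diene) | C=CC(=C)CCC=C(C)C | starting material
31 | protected triene: as 29 with the C2 arm (2E,4E)-1-[(tert-butyldimethylsilyl)oxy]-10-methyl-6-methylideneundeca-2,4,9-trien-2-yl | C=C(/C=C/C=C(/CO[Si](C)(C)C(C)(C)C)[C@@H]1CC[C@]2([C@H](CCCO[Si](c3ccccc3)(c3ccccc3)C(C)(C)C)/C(=C(/C)C=O)CC[C@]2(C)O)[C@H]1O[Si](CC)(CC)CC)CCC=C(C)C | intermediate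
32 | diol: as 31 with C1–OH and side-chain CH2OH free, chain oxygen still TBDPS-protected | C=C(/C=C/C=C(/CO)[C@@H]1CC[C@]2([C@H](CCCO[Si](c3ccccc3)(c3ccccc3)C(C)(C)C)/C(=C(/C)C=O)CC[C@]2(C)O)[C@H]1O)CCC=C(C)C | intermediate
33 | mono-acetate: as 32 with the side-chain CH2OAc | C=C(/C=C/C=C(/COC(C)=O)[C@@H]1CC[C@]2([C@H](CCCO[Si](c3ccccc3)(c3ccccc3)C(C)(C)C)/C(=C(/C)C=O)CC[C@]2(C)O)[C@H]1O)CCC=C(C)C | intermediate
34 | CNP0204268.2: (1S,2S,5S,6R,10S)-1,10-dihydroxy-6-(3-hydroxypropyl)-10-methyl-7-[(Z)-1-oxopropan-2-ylidene]spiro[4.5]decan-2-yl-substituted (2E,4E)-10-methyl-6-methylideneundeca-2,4,9-trienyl acetate (arm attached through its C2) | C=C(/C=C/C=C(/COC(C)=O)[C@@H]1CC[C@]2([C@H](CCCO)/C(=C(/C)C=O)CC[C@]2(C)O)[C@H]1O)CCC=C(C)C | target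

**Step count**
Total: 26 steps. Longest linear sequence: 23 steps (1–5, 7–16, 19–26).

**Steps most likely to fail**

Step 11 (key step). The boat rearrangement is slowed by the alkoxy group on the central allyl carbon and by formation of a quaternary centre. At the temperature it needs, the tertiary allylic silyl ether may ionise, with allylic transposition of the siloxy group or capture of the allyl oxocarbenium ion by the enol ether, or it may eliminate. Fallback: the ring contraction is moved to the vinylogous ester stage, where no ionisable C10–O bond is present. Aldol 11 is cyclised with K2CO3 in MeCN by intramolecular addition–elimination at the bromo-enone to the dihydropyranone F1. F1 is rearranged by heating in PhMe, or with Pd(PPh3)4, the β-diketonate now being a competent leaving group for zerovalent palladium, to the spiro-1,10-dione F2 with the same C5 and C6 configuration. MeMgBr/CeCl3 then adds to the more reactive six-ring carbonyl and the alkoxide is capped with Me3SiCl. The facial selectivity of this addition is not secured, so the C10 epimers would be separated; the route is rejoined at 15.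

Step 8. Incomplete chelation would erode the facial selectivity at C10, and the magnesium alkoxide may close onto the bromo-enone before methyl adds. Fallback: C10 is set on the closed ring by sulfoxide–sulfenate transposition. Aldol 11 is cyclised (K2CO3, MeCN) to the dihydropyranone F1. MeLi/CeCl3 adds axially, trans to the C8 arm, to give mainly the tertiary alcohol F3 with the wrong C10 configuration. PhSH (excess) with a trace of pyridinium tosylate at low temperature converts either C10 epimer through the allyl oxocarbenium ion into the C1 phenylthio ketal F4, in which the ring fusion forces sulfur axial and trans to the C8 arm. Oxidation with 3-chloroperbenzoic acid at −78 °C and warming with Et2NH (Mislow–Evans [2,3] shift) delivers oxygen to C10 on the face that sulfur occupied, which gives 13, where the route is rejoined.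

Step 21. The hexavalent chromium reagent is acidic and may strip silyl ethers or over-oxidise, and the tetrasubstituted enal may form as a mixture of geometric isomers. Fallback: transposition and oxidation are separated. Ph3SiOReO3 (cat.) in Et2O isomerises the tertiary allylic alcohol 27 to the primary allylic alcohol F5 under thermodynamic control, and MnO2 oxidises F5 to 28. The geometric isomers are separated at the enal stage and the unwanted one is recycled by photoisomerisation; the route is rejoined at 28.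

**Further compounds**
F1 | step 11 | (2R)-2-{(1Z)-5-[(tert-butyldiphenylsilyl)oxy]-1-methoxypent-1-en-1-yl}-2,3,6,7-tetrahydrocyclopenta[b]pyran-4(5H)-one | O=C1C[C@H](/C(OC)=C/CCCO[Si](c2ccccc2)(c2ccccc2)C(C)(C)C)OC2=C1CCC2
F2 | step 11 | 6-{3-[(tert-butyldiphenylsilyl)oxy]propyl}-7-methoxyspiro[4.5]dec-7-ene-1,10-dione, C5 and C6 as in 15 | C1CC[C@]2([C@H](CCCO[Si](c3ccccc3)(c3ccccc3)C(C)(C)C)C(OC)=CCC2=O)C1=O
F3 | step 8 | (2R,4R)-2-{(1Z)-5-[(tert-butyldiphenylsilyl)oxy]-1-methoxypent-1-en-1-yl}-4-methyl-2,3,4,5,6,7-hexahydrocyclopenta[b]pyran-4-ol (C10 epimer of 13) | C1CCC2=C1O[C@@H](/C(OC)=C/CCCO[Si](c3ccccc3)(c3ccccc3)C(C)(C)C)C[C@@]2(C)O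
F4 | step 8 | 2-{(1Z)-5-[(tert-butyldiphenylsilyl)oxy]-1-methoxypent-1-en-1-yl}-4-methyl-7a-(phenylsulfanyl)-2,3,5,6,7,7a-hexahydrocyclopenta[b]pyran, sulfur trans to the C2 substituent | CC1=C2CCC[C@@]2(Sc3ccccc3)O[C@@H](/C(OC)=C/CCCO[Si](c3ccccc3)(c3ccccc3)C(C)(C)C)C1
F5 | step 21 | (2Z)-2-[spiro[4.5]decan-7-ylidene]propan-1-ol carrying the substituents of 27 | C[Si](C)(C)/C=C(/CO[Si](C)(C)C(C)(C)C)[C@@H]1CC[C@]2([C@H](CCCO[Si](c3ccccc3)(c3ccccc3)C(C)(C)C)/C(=C(/C)CO)CC[C@]2(C)O)[C@H]1O[Si](CC)(CC)CC
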